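The ratio of coupling partner to solid substrate charged is 1.10, so solid substrate is the limiting reagent on paper.

    initiator → 2 initiating radical (k1 = 0.0533 min⁻¹)
    starting material + initiating radical → capped initiator + first chain carrier (k2 = 3.94 × 10⁵ M⁻¹ min⁻¹)
    coupling partner + first chain carrier → target + second chain carrier (k3 = 1.19 × 10⁵ M⁻¹ min⁻¹)
    starting material + second chain carrier → by-product + first chain carrier (k4 = 1.05 × 10⁵ M⁻¹ min⁻¹)
    2 second chain carrier → ended chains A (k5 = 2 × 10⁶ M⁻¹ s⁻¹)
    solid substrate ⇌ starting material, rate k6*(cs6 - [starting material]) while solid is left; crystals form when [starting material] > cs6 (cs6 = 0.31 M, k6 = 0.0374 min⁻¹)
    first chain carrier + radical scavenger → ended chains B (k7 = 6.00 × 10⁶ M⁻¹ s⁻¹)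
    starting material + target → side product (k8 = 0.0704 M⁻¹ min⁻¹)

solid substrate 1.9 M; coupling partner 2.09 M; initiator 38 mM; radical scavenger 1.9 mM; time 30 min

- percent here means solid substrate units held: one side product counts as two
- for a step with 2 of a species take k times the square, and two of it per event
- solid substrate is a solid; its amount is given per volume of the solution
- at the start none of the solid substrate is in solution
- starting material means what is dissolved; the solid is not counted in it
- run time (flask): 30 min

- amount of target at 30 min, in percent of the solid substrate charged
- concentration of starting material in solution at 3.0 min, in percent of saturation
- the change that raises the amount of target at 30 min, in percent of the solid substrate charged most ("none" if none brings more than 2 percentage points) (oak / birch / elm / none)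
- amount of target at 30 min, in percent of the solid substrate charged, after birch

- oak: doubling the solubility in step 6, all else as stated
- birch: doubling the dissolution coefficient of step 6, all else as stated
- elm: doubling the amount of coupling partner, all else as stated

1. Write the balance of solid substrate. What dissolves stands as starting material, target, side product or ended chains B; first chain carrier is the passage to target and to ended chains B.

2. First guess: the charge can become target. Objection: it must dissolve first. So take the feed ceiling, the dissolution coefficient times the solubility times the time, over the solid charged: 18.3%. That is what an empty solution can receive.

3. Objection: the solution may fill, and inflow then falls. Balance the radicals: initiator makes two per event, and termination takes two. So [second chain carrier] is near 4.11 × 10⁻⁶ M. Starting material then has a half-life, by its step with second chain carrier, of 1.61 min, which is short against the run. Inflow against loss gives a standing 0.0161 M, or 5.19% of saturation. The pool needs time to rise, and 3.0 min is 1.86 of those half-lives, so read this as a high estimate for that moment.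

4. Objection: initiator fades, with a half-life of 13 min. Let [second chain carrier] follow the root of [initiator]. At 30 min the pool is then 0.0466 M.

5. Commit. Take half the final pool as the mean shortfall in inflow, then subtract the final pool. Target comes to 14.5%. Leave out the side product: at the final pool, target's half-life by its step with starting material is 3.52 h, long against the run.

6. Compare the changes. Oak and birch each double the ceiling, and oak keeps the smaller back-term, so choose oak. Elm leaves the ceiling alone and shortens the life of first chain carrier, whose half-life by its step with coupling partner is 1.67 × 10⁻⁴ s, already shorter than starting material's. For birch, doubling ceiling and pool gives 26.2%.

The forecast gives 13.1% for y, 4.7% for sat, oak as best and 21.8% for yb. Its ground: “The chain is fast enough to hold dissolved starting material far below saturation”. My figures of 14.5% for y and 26.2% for yb stand above its own.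

The simulation gives 13.7%, 4.26%, oak and 23.8%. The gains are 12 percentage points for oak, 10 points for birch and 0 points for elm.

Target stands at 0.749 of the ceiling, and this flask is not at rest at 30 min. Solid substrate still reads 83.2%, and starting material is made 1.10 times faster than it is used. At 60.0 min target reads 23.0%, under that time's ceiling of 36.6%. Ten times the time reverses the gain: at 300 min target reads 2.87%, less than at 30 min, with side product at 80.6% and solid substrate at 2.43%.

Now take the neighbour with 1.1 M of solid substrate. The same inflow over a smaller charge lifts the ceiling to 31.6%, and the same share of it gives 23.7%. The simulation gives 23.7% for that flask.

The numbers were chosen freely; the rest is arithmetic.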